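The readings are simulated from invented constants.

The constants I can read from epsilon are a first slope, a later slope and a tail.

| setting | epsilon | gamma | midnight | winter |
|---|---|---|---|---|
| electrophile | 20 mM | 20 mM | 20 mM | 20 mM |
| nucleophile | 1 equiv | 1 equiv | 1.00 equiv | 1.00 equiv |
| free base | 1.2 equiv (fed, over 20 min) | 1.7 equiv (fed, over 20 min) | 1.00 equiv (fed, over 20 min) | 1.50 equiv (fed, over 20 min) |
| remark | run made earlier | run made earlier |  |  |
| time |  |  | 50 min | 50 min |

epsilon run (percent of the electrophile charged)

| time / min | electrophile / % | target / % |
|---|---|---|
| 1.50 | 52.1 | 45.0 |
| 5.00 | 32.0 | 59.7 |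
| 8.00 | 20.4 | 67.9 |
| 15.0 | 5.9 | 80.1 |
| 20.0 | 1.7 | 83.9 |
| 25.0 | 0.4 | 83.9 |

gamma run (percent of the electrophile charged)

| time / min | electrophile / % | target / % |
|---|---|---|
| 4.00 | 32.4 | 61.5 |
| 8.00 | 15.0 | 76.5 |
| 12.0 | 4.6 | 82.1 |
| 15.0 | 3.2 | 84.6 |
| 20.0 | 0.5 | 87.3 |
| 25.0 | 1.4 | 87.4 |

- what was read earlier has a scatter of 1 percentage point, one standard deviation
- what has gone from electrophile into another species counts as reacted, even if it can come back

- part of the electrophile that has reacted at the end, midnight
- part of the electrophile that has reacted at the end, winter
- what raising the equivalents of free base from its lowest to its highest value here does to the part of the electrophile that has reacted (changes below 5 percentage points count as none) (it falls / no change / it rises)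

In epsilon the target climbs at 0.300 /min of the charge up to 1.50 min, then at 0.0273 /min between 5.00 min and 8.00 min. After that, electrophile falls with a half-life of about 2.79 min, as a reading.

I read the two slopes as a jump and a ramp. Each turn sets acid free, and I take its capture as instant: by free base where there is some, otherwise by a second nucleophile. So the target ceiling is 0.5 times the sum of nucleophile and base fed, capped at 1 charge. Before any base has been fed it stands at 0.500. In this reckoning free base is the limiting reagent on the ramp. For epsilon the ramp slope should be 0.0300 /min, which agrees with the reading within its scatter.

In midnight the curve therefore jumps towards 0.500, then climbs at 0.0250 /min. Its knee comes at 20.0 min, where the ceiling reaches 1.00. In winter the knee comes earlier, at 13.3 min, and the uncapped sum ends at 1.25, above the charge, so the cap of 1 charge holds. If the midnight tail starts at the knee from epsilon's reading of 5.9% and runs like epsilon's, the remaining 30.0 min is long against the half-life. That gives >99.9% reacted. Winter has longer after its knee than midnight, so I expect no change.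

The forecast gives 99.6% for midnight, 100% for winter and no change, in its words: “It then decays with a half-life of a few minutes, so it is essentially gone by 50 min.”

The flask gives 99.9% for midnight, 99.9% for winter and no change, a difference of 0.021 percentage points.

    acid set free + free base ⇌ salt of the base, settled at all times (K = 6.40 × 10⁵ /M)
    nucleophile + acid set free ⇌ protonated nucleophile, settled at all times (K = 7900 /M)
    2 electrophile → self-condensation product (k = 1.70 × 10⁻⁵ /M/s)
    electrophile ⇌ dormant form (K = 24.0, k = 5.60 × 10⁻⁴ /s)
    electrophile + nucleophile ⇌ acid set free + target (K = 10.0, k = 0.860 /M/s)

The neighbouring flask is midnight with 0.400 equiv of free base, so I reckon its ceiling as 0.700. Its target stands at 69.5% after 50.0 min. Free base is down to 0.22% of its own charge, and free nucleophile to 4.5%. Protonated nucleophile holds 26.0% of the nucleophile charge. The electrophile counted as reacted in this neighbouring flask is 95.2%, and the dormant form holds 25.7% of the electrophile charge.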